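The readings were computed with constants of no real substance; noise was put on by code.

At early times the amber run climbs fast: target reads 6.7% at 0.200 h, has its highest reading, 9.0%, at 0.500 h, then sinks slowly.

| flask | substrate | first nucleophile | second nucleophile | remark | time |
|---|---|---|---|---|---|
| amber | 0.50 M | 0.50 M | 0.50 M | run made earlier |  |
| teal | 0.70 M | 0.50 M | 0.50 M | run made earlier |  |
| ochre | 1.1 M | 0.50 M | 0.50 M | run made earlier |  |
| north-west | 0.50 M | 0.500 M | 0.500 M | everything together at the start | 6.0 h |
| east | 0.50 M (fed, over 4.0 h) | 0.500 M | 0.500 M | all else is in the flask from the start; the feed brings no volume worth counting | 6.0 h |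
| south-east | 0.50 M | 0.500 M | 0.500 M (fed, over 4.0 h) | all else is in the flask from the start; the feed brings no volume worth counting | 6.0 h |

- amber (time / h: target / %): 0.200: 6.7; 0.500: 9.0; 1.00: 7.4; 1.50: 6.8; 2.00: 6.4; 3.00: 5.8; 4.00: 5.2
- teal (time / h: target / %): 0.417: 9.0; 1.00: 8.1; 2.00: 5.5; 3.00: 5.1; 4.00: 5.3; 6.00: 4.9; 8.00: 5.0
- ochre (time / h: target / %): 1.00: 7.0; 2.00: 4.3; 3.00: 5.1; 4.00: 4.2; 5.00: 4.7; 6.00: 4.3; 8.00: 4.1

(scatter of a reading: 0.3 percentage points)

- the analysis behind the earlier runs scatters by 0.3 percentage points, standard deviation

- which flask leads in amount of target, in percent of the substrate charged ("all alike" within 1.5 percentage points) (north-west / east / south-east / all alike)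
- how much target is there at the end, in percent of the substrate charged: north-west
- how much target is there at the end, in percent of the substrate charged: east
- how much target is there at the end, in percent of the substrate charged: south-east

So target seems to be made in one short early stretch. The time of the highest amber reading, 0.500 h, is taken here as the capture window: the time for which first nucleophile is assumed to last, treated as a first-order lifetime. The late teal and ochre readings are 5.0% and 4.1% at substrate charges of 0.70 M and 1.1 M, so the percentage follows the charge weakly.

North-west repeats amber, so it should stay near 5.2%. But east feeds substrate over 4.0 h, much longer than the window, so 12.5% of it has entered when the window ends. This reckoning therefore gives east 0.650%. In south-east the same share, 12.5%, of the second nucleophile has entered when the window ends, so this reckoning places south-east above north-west, without a figure.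

The forecast gives 4.6%, 3% and 15% for north-west, east and south-east, with south-east ahead, because “the first nucleophile captures far more substrate”.

The flasks give 5.45%, 0.985% and 7.17%, and south-east leads.

    first nucleophile → decomposed reagent (k = 0.0329 min⁻¹)
    first nucleophile + intermediate → target (k = 81.6 M⁻¹ min⁻¹)
    intermediate → solvolysis product (k = 8.46 min⁻¹)
    substrate → intermediate (k = 0.0110 min⁻¹)
    target ⇌ isomer of the product (K = 2.90, k = 0.0342 min⁻¹)
    substrate + intermediate → side product (k = 0.143 M⁻¹ min⁻¹)
    second nucleophile + intermediate → other capture product (k = 25.9 M⁻¹ min⁻¹)

By decomposition alone, first nucleophile has a half-life of 0.35 h in north-west, shorter than the 4.0 h of either feed, and in south-east 82% of the decomposition up to 6.0 h is over at 0.600 h, when solvolysis of intermediate has done 21% of its turnover up to that end. East holds 18.1% of the north-west target, against the 12.5% reckoned from the window.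

For the neighbour of south-east with 2.0 M of first nucleophile, falling back to the usual charge is reckoned to take 1.39 further lifetimes, so its window is reckoned at 1.19 h and, with target scaled by the window from south-east, target at 17.1%. That neighbour flask gives 12.6%.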